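**Retrosynthetic overview**
- Target triacid ⇐ its trimethyl ester ⇐ β-face dihydroxylation of a ring A 2-ene, with the 16-ene masked as its epoxide while ring A is built.
- Ring A ⇐ ring-closing metathesis (C2=C3); C10 quaternary centre by β-face allylation of a ring B glutaconate anion, C4–C5 by α-face Michael addition to the resulting C5=C6 enoate, C18 by in-ring enolate methylation.
- Ring D ⇐ oxidative palladium cycloalkenylation (C13–C16) of a C14 silyl enol ether onto the C8 allyl group; the C14 carbonyl is then removed.
- Ring B ⇐ enantioselective phosphine-catalysed [3+2] annulation (C6–C8 and C9–C10) of dimethyl penta-2,3-dienedioate onto 2-allylcyclohex-2-enone; this sets C8 and C9.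
- Order of ring formation: C (bought as the cyclohexenone) → B → D → A.

Assumption: gibberellane numbering (C1–C20) and the conventional gibberellin α/β descriptors (H-5 and H-9 β) are used for all intermediates; the antipode of the step 3 catalyst that gives the 8,9-configuration shown is used; C6 (until step 11), C4 (until step 11) and the epoxide carbon C16 are uncontrolled and drawn without configuration.

**Step 1**
Reactants: 1 dimethyl 3-oxopentanedioate
Product: 2 dimethyl penta-2,3-dienedioate
Conditions: 2-chloro-1,3-dimethylimidazolinium chloride (1.1 equiv), Et3N (2.2 equiv), CH2Cl2, 0 °C to rt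
Reagents that add atoms: none
Why: Dehydration of the enolised β-keto diester through its O-amidinium derivative (activation then E1cB elimination) gives the allene-1,3-diester; the allene is racemic, and its axis is erased again in step 3.

**Step 2**
Reactants: 3 2-iodocyclohex-2-en-1-one
Product: 4 2-allylcyclohex-2-en-1-one
Conditions: allylSnBu3 (1.2 equiv), Pd2(dba)3 (2.5 mol%), AsPh3 (10 mol%), CuI (10 mol%), NMP, 25 °C
Reagents that add atoms: allyltributylstannane, C=CC[Sn](CCCC)(CCCC)CCCC
Why: Stille coupling of an α-iodoenone under zerovalent palladium with copper co-catalysis is a standard C(sp2)–C(sp3) coupling; no stereocentre is formed.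

**Step 3**
Reactants: 2 dimethyl penta-2,3-dienedioate; 4 2-allylcyclohex-2-en-1-one
Product: 5 dimethyl (3aR,7aS)-7a-allyl-7-oxo-3a,4,5,6,7,7a-hexahydro-1H-indene-1,3-dicarboxylate (rings B and C; C8 and C9 set; C6 epimers)
Conditions: Ph2PCH2CH(NHCOAr)CH(CH3)OSiPh2tBu from L-threonine (Ar = 3,5-(CF3)2C6H3, 10 mol%), toluene, 4 Å molecular sieves, 25 °C, 2 (1.5 equiv) added over 6 h
Reagents that add atoms: none
Why: Proposed new method: enantioselective phosphine-catalysed [3+2] annulation of an allene-1,3-diester with an α-alkyl cyclic enone to give a ring-fusion quaternary centre — the phosphine adds to the central allene carbon (erasing the allene axis, so racemic 2 converges on one symmetrical phosphonium dienolate), the amide N–H binds and activates the enone carbonyl, one ester-bearing terminus adds to C9 on the face chosen by the catalyst, the tertiary C8 enolate closes onto the vinylphosphonium carbon that carries the second ester, and proton shift with β-elimination frees the catalyst and leaves the C10=C5 double bond; the cis ring fusion (allyl cis to H-9) is forced by the five-membered ring, and the closest known chemistry is the Lu allenoate–enone [3+2] annulation and its asymmetric versions with β-substituted and exocyclic enones, which has not been shown for α-alkyl cycloalkenones or for allene-1,3-diesters.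

**Step 4**
Reactants: 5 bicyclic keto diester
Product: 6 C14 tert-butyldimethylsilyl enol ether of 5 (C13=C14)
Conditions: LiN(SiMe3)2 (2.2 equiv), THF, −78 °C; TBSOTf (1.1 equiv), −78 to 0 °C; pH 7 buffer
Reagents that add atoms: tert-butyldimethylsilyl trifluoromethanesulfonate, CC(C)(C)[Si](C)(C)OS(=O)(=O)C(F)(F)F
Why: In the dianion the harder ketone enolate is silylated on oxygen before the stabilised glutaconate anion, and the ketone can only enolise towards C13 because C8 is quaternary (regiospecific silyl enol ether formation); no stereocentre changes.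

**Step 5**
Reactants: 6 silyl enol ether
Product: 7 tricyclic 14-oxo-16-methylene diester (rings B, C and D)
Conditions: Pd(OAc)2 (10 mol%), O2 (1 atm), DMSO, 45 °C
Reagents that add atoms: none
Why: Oxidative cycloalkenylation with divalent palladium (Saegusa-type enolate–alkene coupling): C13 adds 5-exo to the palladium-bound allyl alkene and β-hydride elimination gives the exocyclic methylene of the bicyclo[3.2.1]octanone; the C13 configuration is fixed by C8 because the two-carbon bridge can span only one face.

**Step 6**
Reactants: 7 tricyclic keto diester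
Product: 9 tricyclic 16-methylene diester with C14 as CH2, via tosylhydrazone 8 (not isolated)
Conditions: TsNHNH2 (1.3 equiv), PPTS (5 mol%), THF, 4 Å molecular sieves, 60 °C; then catecholborane (2.5 equiv), 0 °C; then NaOAc·3H2O, 65 °C
Reagents that add atoms: none
Why: Hydrazone formation at the strained bridging ketone, hydride addition and diazene fragmentation (Caglioti-type tosylhydrazone deoxygenation) remove the carbonyl without touching the esters or the 1,1-disubstituted alkene; no stereocentre changes.

**Step 7**
Reactants: 9 tricyclic diester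
Product: 10 16,17-epoxide of 9
Conditions: mCPBA (1.1 equiv), NaHCO3, CH2Cl2, 0 °C
Reagents that add atoms: 3-chloroperoxybenzoic acid, OOC(=O)c1cccc(Cl)c1
Why: Prilezhaev epoxidation takes only the electron-rich exocyclic alkene and leaves the enoate, which masks the 16-ene against the later metathesis and dihydroxylation; the epoxide configuration is irrelevant.

**Step 8**
Reactants: 10 epoxy glutaconate
Product: 11 C10-allylated C5=C6 enoate (allyl β; C20 ester α)
Conditions: NaH (1.05 equiv), THF–DMF 4:1, 0 °C; allyl bromide (1.2 equiv), 0 to 25 °C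
Reagents that add atoms: allyl bromide, C=CCBr
Why: Alkylation of the vinylogous malonate anion occurs at the less hindered terminus C10 (C6 is flanked by quaternary C8) and anti to the pseudoaxial C9–C11 bond, i.e. on the β-face, which sets C10 and moves the double bond to C5=C6.

**Step 9**
Reactants: 11 allylated enoate
Product: 12 Michael adduct with C4H(CO2Me)(vinyl) at C5α (H-5 β)
Conditions: methyl but-3-enoate (2.0 equiv), LiN(iPr)2 (2.0 equiv), THF, −78 °C; then 11, −78 to −30 °C; AcOH, −78 °C
Reagents that add atoms: methyl but-3-enoate, C=CCC(=O)OC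
Why: Michael addition of the lithium dienolate through its α-carbon to the non-enolisable enoate; attack at C5 anti to the pseudoaxial β-allyl group of the rigid cyclopentene sets C5 (C4 α, trans A/B relationship), while C4 and C6 form as mixtures that are fixed in step 11.

**Step 10**
Reactants: 12 Michael adduct
Product: 13 ring A 2-ene (C4–H ester)
Conditions: second-generation Hoveyda–Grubbs catalyst (5 mol%), CH2Cl2 (5 mM), 40 °C
Reagents that add atoms: none
Why: Ring-closing metathesis of the C10 allyl and C4 vinyl groups, the only alkenes present, closes the trans-fused cyclohexene with C2=C3; no stereocentre is formed.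

**Step 11**
Reactants: 13 ring A 2-ene
Product: 15 C4-methylated triester with 6β-ester, via C6-epimer mixture 14 (not isolated)
Conditions: LiN(iPr)2 (1.1 equiv), THF–HMPA, −78 °C; MeI (1.5 equiv), −78 to −20 °C; evaporate volatiles; KOtBu (0.3 equiv), t-BuOH–THF, 25 °C
Reagents that add atoms: iodomethane, CI
Why: The doubly activated C4–H gives the ester dienolate, which is methylated at the α-carbon from the equatorial β-face away from the axial C20 ester (sets C4: 18-methyl β, 19-ester α), and catalytic tert-butoxide then equilibrates C6 to the more stable ester trans to C4 (enolate alkylation followed by thermodynamic epimerisation).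

**Step 12**
Reactants: 15 methylated triester
Product: 16 2β,3β-diol
Conditions: OsO4 (5 mol%), NMO (1.5 equiv), acetone–H2O 5:1, 25 °C
Reagents that add atoms: N-methylmorpholine N-oxide, C[N+]1([O-])CCOCC1; water, O
Why: Upjohn dihydroxylation of the only alkene; osmium adds to the β-face, anti to the axial C19 and C20 esters, which sets C2 and C3 together.

**Step 13**
Reactants: 16 epoxy diol
Product: 17 trimethyl ester of the target gibberellin (2β,3β-diol with the 16-ene restored)
Conditions: Ph3P=Se (1.5 equiv), CF3CO2H (1.2 equiv), CH2Cl2, 25 °C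
Reagents that add atoms: none
Why: Selenium-for-oxygen exchange gives an episelenide that extrudes selenium and returns the exocyclic 16-ene (phosphine selenide epoxide deoxygenation); no ring stereocentre is touched.

**Step 14**
Reactants: 17 trimethyl ester of the target gibberellin
Product: 18 2β,3β-dihydroxygibberell-16-ene-7,19,20-trioic acid (the target gibberellin)
Conditions: LiSPr (12 equiv), HMPA, 25 to 50 °C; then 1 M HCl to pH 3
Reagents that add atoms: none
Why: Thiolate attacks the methyl carbons (SN2 ester dealkylation), so the hindered C19 and C20 esters are cleaved without hydrolysis conditions and without base strong enough to epimerise C6 or trigger retro-aldol at C3.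

**Compound list**
1 | dimethyl 3-oxopentanedioate | COC(=O)CC(=O)CC(=O)OC | starting material
2 | dimethyl penta-2,3-dienedioate (racemic allene) | COC(=O)C=C=CC(=O)OC | intermediate
3 | 2-iodocyclohex-2-en-1-one | O=C1CCCC=C1I | starting material
4 | 2-allylcyclohex-2-en-1-one | O=C1CCCC=C1CC=C | intermediate
5 | dimethyl (3aR,7aS)-7a-allyl-7-oxo-3a,4,5,6,7,7a-hexahydro-1H-indene-1,3-dicarboxylate (cis-fused rings B/C; C10=C5; C6 epimers, converge in step 8) | C=CC[C@]12C(=O)CCC[C@H]1C(C(=O)OC)=CC2C(=O)OC | intermediate
6 | C13=C14 tert-butyldimethylsilyl enol ether of 5 | C=CC[C@]12C(O[Si](C)(C)C(C)(C)C)=CCC[C@H]1C(C(=O)OC)=CC2C(=O)OC | intermediate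
7 | rings B/C/D tricycle: 14-oxo, 16-methylene, C10=C5, methyl esters at C6 and C10, 9β-H | C=C1C[C@]23C(=O)[C@H]1CC[C@H]2C(C(=O)OC)=CC3C(=O)OC | intermediate
8 | C14 N-tosylhydrazone of 7 | C=C1C[C@]23C(=NNS(=O)(=O)c4ccc(C)cc4)[C@H]1CC[C@H]2C(C(=O)OC)=CC3C(=O)OC | intermediate
9 | 14-deoxo analogue of 7 (C14 = CH2) | C=C1C[C@]23C[C@H]1CC[C@H]2C(C(=O)OC)=CC3C(=O)OC | intermediate
10 | 16,17-epoxide of 9 (spiro-oxirane at C16) | C1OC12C[C@]34C[C@H]2CC[C@H]3C(C(=O)OC)=CC4C(=O)OC | intermediate
11 | 10β-allyl-10α-methoxycarbonyl C5=C6 enoate, 16,17-epoxide | C1OC12C[C@]34C[C@H]2CC[C@H]3[C@@](CC=C)(C(=O)OC)C=C4C(=O)OC | intermediate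
12 | 5α-[1-(methoxycarbonyl)prop-2-enyl] adduct of 11 (5β-H; C4 and C6 epimers) | C1OC12C[C@]34C[C@H]2CC[C@H]3[C@@](CC=C)(C(=O)OC)[C@@H](C(C=C)C(=O)OC)C4C(=O)OC | intermediate
13 | tetracyclic 2-ene with C4–H: trimethyl 16,17-epoxy-18-nor-gibberell-2-ene-7,19,20-trioate (C4 and C6 epimers) | C1OC12C[C@]34C[C@H]2CC[C@H]3[C@]5(C(=O)OC)CC=CC(C(=O)OC)[C@H]5C4C(=O)OC | intermediate
14 | trimethyl 16,17-epoxygibberell-2-ene-7,19,20-trioate, 18-methyl β, C6 epimers | C1OC12C[C@]34C[C@H]2CC[C@H]3[C@]5(C(=O)OC)CC=C[C@@](C)(C(=O)OC)[C@H]5C4C(=O)OC | intermediate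
15 | as 14 with 6β-methoxycarbonyl | C1OC12C[C@]34C[C@H]2CC[C@H]3[C@]5(C(=O)OC)CC=C[C@@](C)(C(=O)OC)[C@H]5[C@@H]4C(=O)OC | intermediate
16 | 2β,3β-dihydroxy-16,17-epoxy trimethyl ester | C1OC12C[C@]34C[C@H]2CC[C@H]3[C@]5(C(=O)OC)C[C@H](O)[C@H](O)[C@@](C)(C(=O)OC)[C@H]5[C@@H]4C(=O)OC | intermediate
17 | trimethyl 2β,3β-dihydroxygibberell-16-ene-7,19,20-trioate (trimethyl ester of the target gibberellin) | C=C1C[C@]23C[C@H]1CC[C@H]2[C@]1(C(=O)OC)C[C@H](O)[C@H](O)[C@@](C)(C(=O)OC)[C@H]1[C@@H]3C(=O)OC | intermediate
18 | 2β,3β-dihydroxygibberell-16-ene-7,19,20-trioic acid (the target gibberellin; 18-methyl β, 19- and 20-carboxyl α, 6β-carboxyl, 5β-H, 9β-H) | C=C1C[C@]23C[C@H]1CC[C@H]2[C@]1(C(=O)O)C[C@H](O)[C@H](O)[C@@](C)(C(=O)O)[C@H]1[C@@H]3C(=O)O | target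

**Step count and risks**
Total step count: 14. Longest linear sequence: 13 steps (3 → 18 through steps 2–14; the branch from 1 is equally long).

Three steps most likely to fail:

Step 3 (the new annulation). The α-alkyl enone may be too weak an acceptor, the allene diester may oligomerise, or the enantioselectivity may be low. The fallback sets out from 4 and comes back at 5, using iminium activation and stepwise ring closure. Primary-amine catalysis (9-amino-9-deoxy-epi-quinine or 9-amino-9-deoxy-epi-quinidine, pseudoenantiomer chosen for the drawn configuration of F1; benzoic acid, toluene) adds methyl nitroacetate to C9 of 4 to give methyl 2-nitro-2-(2-allyl-3-oxocyclohexyl)acetate F1. Annulation of F1 with methyl 2-bromoacrylate (Cs2CO3, MeCN, 0 to 25 °C; Michael addition of the nitronate, then displacement of bromide by the C8 enolate) closes ring B as the cis-fused dimethyl 7a-allyl-3-nitro-7-oxo-octahydroindene-1,3-dicarboxylate F2. DBU (THF, 25 °C) then eliminates nitrous acid across C10–C5 and gives 5.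

Step 6 (deoxygenation of the hindered bridging ketone). Hydrazone formation next to quaternary C8 may stall. The fallback sets out from 7 and comes back at 9, by radical deoxygenation. NaBH4 (MeOH, 0 °C) gives the C14 alcohol F3. Thiocarbonyldiimidazole with DMAP (CH2Cl2, 40 °C) gives the C14 O-(imidazol-1-ylthiocarbonyl) derivative F4. Barton–McCombie reduction (Bu3SnH, AIBN, toluene, 90 °C) gives 9.

Step 9 (Michael addition at C5). The dienolate may react through its γ-carbon, react sluggishly next to quaternary C10, or show poor facial selectivity, because the α-face is also the side on which ring C lies. The fallback sets out from 11 and comes back at 14, using a smaller stabilised nucleophile and closing ring A by Horner–Wadsworth–Emmons olefination instead of metathesis. The sodium salt of trimethyl phosphonoacetate (NaH, THF, 0 to 40 °C) adds to C5 to give the 5α-[(dimethoxyphosphoryl)(methoxycarbonyl)methyl] adduct F5. Hydroboration of the allyl group (9-BBN, THF; NaBO3·4H2O) gives the primary C3 alcohol F6, and Dess–Martin oxidation gives the C3 aldehyde F7. Intramolecular Horner–Wadsworth–Emmons reaction (LiCl, DBU, MeCN) gives the ring A 3-ene ester F8 (C3=C4–CO2Me). Deconjugative α-methylation of its dienolate (LiN(iPr)2, THF–HMPA, −78 °C; MeI) gives 14, which is equilibrated to 15 as in step 11.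

**Further compounds**
F1 | step 3 | methyl 2-nitro-2-(2-allyl-3-oxocyclohexyl)acetate (C9 as in 5; C8 and C10 epimers) | C=CCC1C(=O)CCC[C@H]1C([N+](=O)[O-])C(=O)OC
F2 | step 3 | dimethyl (3aR,7aS)-7a-allyl-3-nitro-7-oxo-octahydro-1H-indene-1,3-dicarboxylate (cis-fused; C6 and C10 epimers) | C=CC[C@]12C(=O)CCC[C@H]1C([N+](=O)[O-])(C(=O)OC)CC2C(=O)OC
F3 | step 6 | 14-hydroxy analogue of 7 (C14 epimers) | C=C1C[C@]23C(O)[C@H]1CC[C@H]2C(C(=O)OC)=CC3C(=O)OC
F4 | step 6 | 14-O-(imidazol-1-ylthiocarbonyl) derivative of F3 | C=C1C[C@]23C(OC(=S)n4ccnc4)[C@H]1CC[C@H]2C(C(=O)OC)=CC3C(=O)OC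
F5 | step 9 | 5α-[(dimethoxyphosphoryl)(methoxycarbonyl)methyl] adduct of 11 | C1OC12C[C@]34C[C@H]2CC[C@H]3[C@@](CC=C)(C(=O)OC)[C@@H](C(P(=O)(OC)OC)C(=O)OC)C4C(=O)OC
F6 | step 9 | 10β-(3-hydroxypropyl) analogue of F5 | C1OC12C[C@]34C[C@H]2CC[C@H]3[C@@](CCCO)(C(=O)OC)[C@@H](C(P(=O)(OC)OC)C(=O)OC)C4C(=O)OC
F7 | step 9 | 10β-(3-oxopropyl) analogue of F5 | C1OC12C[C@]34C[C@H]2CC[C@H]3[C@@](CCC=O)(C(=O)OC)[C@@H](C(P(=O)(OC)OC)C(=O)OC)C4C(=O)OC
F8 | step 9 | tetracyclic ring A 3-ene ester (C3=C4–CO2Me; C6 epimers) | C1OC12C[C@]34C[C@H]2CC[C@H]3[C@]5(C(=O)OC)CCC=C(C(=O)OC)[C@H]5C4C(=O)OC
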